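The earlier runs and the new flask were generated by integration from invented constants, noise included.

Substrate charged at 2.0 M meets partner at 2.20 M in the grey flask and at 1.1 M in the violet run.

| flask | substrate | partner | temperature | remark | time |
|---|---|---|---|---|---|
| grey | 2 M | 2.2 M | 40 °C | the very flask that is asked about, followed so far |  |
| violet | 2 M | 1.1 M | 35 °C | run made earlier |  |
| flask | 2.0 M | 2.20 M | 40 °C |  | 20 min |

| grey: time / min | grey: target / % | violet: time / min | violet: target / % |
|---|---|---|---|
| 1.00 | 11 | 0.667 | 4 |
| 3.00 | 27 | 1.00 | 9 |
| 6.00 | 31 | 2.00 | 17 |
| 8.00 | 33 | 3.00 | 21 |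
| 12.0 | 36 | 5.00 | 30 |
| 15.0 | 38 | 8.00 | 37 |

(each reading ± 2 percentage points)

1. target, in percent of the substrate first charged, at 20 min
2. what to do for the largest gain in target; "none" if nothing gains more than 2 percentage points (Saturday's / Tuesday's / Friday's / none)
3. target present, with what was taken out counted in, in percent of the substrate first charged, after Tuesday's
4. target present, with what was taken out counted in, in percent of the substrate first charged, after Friday's

- Saturday's: at 20 min raise the temperature by 10 K, then wait 40 min
- Tuesday's: change nothing and wait 40 min more
- Friday's: at 20 min take out 90 % of the target then present, then wait 40 min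

- removed target is counted in

The grey run climbs to 27 % by 3.00 min and then breaks, with 31 % at 6.00 min. The violet run, with half the partner at 35 °C, stands unbroken and higher, at 37 % at 8.00 min. The reckoning here follows one molecule of substrate to a fork: it turns to target or it is caught, and partner does the catching. The break reading, good to 2 percentage points, then gives odds of 2.23 against target: the loss odds, the share not turned to target over the share turned at the break, a selectivity factor.

Partner first. If the odds scale with c(partner), the violet charge has 1.11, temperature apart, and a break near 47.3 %, higher than its last reading. Time next. The grey tail gains 5 points from 8.00 min to 15.0 min, and a straight line gives 41.6 % at 20 min. That creep reads as caught material returning to the fork. Removal next. Target is an outcome of the fork, not a catcher, so Friday's should gain as much as Tuesday's. Heat last. Release should quicken with 10 K more, so this reckoning picks Saturday's.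

The forecast gives 40.5 % at 20 min, and 50 % after Tuesday's and after Friday's alike. It chooses Tuesday's and parts from the reckoning here on heat: “Heating would probably speed the death.”

The flask gives 40.6 % at 20 min. Tuesday's reaches 50.4 %, a gain of 9.7 points, and Friday's reaches 50.4 %, the same gain. Saturday's gains 17 points, more than either, so the answer is Saturday's.

    substrate → intermediate A (k = 4.60 min⁻¹, Ea = 77.0 kJ mol⁻¹)
    substrate → target (k = 0.0640 min⁻¹, Ea = 82.0 kJ mol⁻¹)
    partner + intermediate A ⇌ intermediate B (K = 5.20 M⁻¹, k = 0.170 M⁻¹ min⁻¹, Ea = 52.0 kJ mol⁻¹, ΔH = −4.00 kJ mol⁻¹)
    intermediate B ⇌ intermediate C (K = 0.320, k = 0.130 min⁻¹, Ea = 98.0 kJ mol⁻¹, ΔH = −45.0 kJ mol⁻¹)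
    intermediate A → target (k = 0.200 min⁻¹, Ea = 82.0 kJ mol⁻¹)
    intermediate A → decomposed reagent (k = 0.110 min⁻¹, Ea = 92.0 kJ mol⁻¹)
    (constants at 40 °C)

The loss odds, read from one scattered reading, put 69.0 % of the substrate outside target at 6.00 min in the grey run; this is no final split, since the flask left until 200 min holds 62.1 % as target. At 20 min the grey flask holds 36.2 % parked as intermediate B and intermediate C, beside 21.6 % as decomposed reagent. Saturday's gain draws on that parked material: without the back reaction of intermediate B, or without the path from intermediate A to target, it falls from 17 points to 0 points. In the neighbour charged with 1.3 M of partner, the odds scale to 1.32, which puts a break near 43.2 %. That neighbour gives 48.5 % at 20 min.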